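**Retrosynthesis**
1. Peperomin C (9) comes from trans-selective α-methylation of the β-(diarylmethyl)-γ-butyrolactone 7, so C3 is set by C4.
2. Lactone 7 comes from 5 by removing the C5 carbon handle: oxidation to the acid, then photochemical hydrodecarboxylation. This erases the C5 stereocentre after it has directed C4.
3. Lactone 5 comes from the photochemical C4–CH(Ar)₂ bond-forming radical addition of Ar₂CH₂ (3) to the chiral butenolide 4, anti to its CH₂OH group.
4. Diarylmethane 3 comes from a Suzuki coupling. No new ring is formed, because the lactone ring is already present in 4 and both aryl rings are purchased.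

Assumption: (S)-5-(hydroxymethyl)furan-2(5H)-one (4) is bought, as it is made commercially from D-ribonolactone.

**Step 1**
Reactants: 1 (3,4,5-trimethoxybenzyl chloride) + 2 (3,4,5-trimethoxyphenylboronic acid)
Product: 3 (bis(3,4,5-trimethoxyphenyl)methane)
Conditions: Pd(PPh₃)₄ (5 mol%), K₂CO₃ (3 equiv), THF/H₂O 4:1, 65 °C, 12 h
Reagents that add atoms: none
Why: Suzuki–Miyaura benzyl–aryl coupling gives the symmetrical diarylmethane, which has no stereocentre.

**Step 2**
Reactants: 4 ((S)-5-(hydroxymethyl)furan-2(5H)-one) + 3 (4 equiv)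
Product: 5 ((4R,5S)-4-[bis(3,4,5-trimethoxyphenyl)methyl]-5-(hydroxymethyl)oxolan-2-one)
Conditions: TBADT (tetrabutylammonium decatungstate, 2 mol%), MeCN, 390 nm LEDs, N₂, rt, 24 h
Reagents that add atoms: none
Why: Proposed new method: excited decatungstate abstracts the weak Ar₂CH–H of 3 by HAT, the bulky, electron-rich bis(3,4,5-trimethoxyphenyl)methyl radical adds to C4 of the butenolide anti to the C5 CH₂OH (trans-4,5, which fixes the C4 configuration), and the α-carbonyl radical is reduced and protonated by back-HAT from H⁺W₁₀O₃₂⁵⁻. The closest known reaction is the TBADT benzylic C–H Giese addition to butenolides and enones; the new elements are the hindered diarylmethane and the unprotected γ-hydroxymethyl butenolide. C3 is a CH₂ at this stage, so it carries no stereochemistry yet.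

**Step 3**
Reactants: 5
Product: 6 ((2S,3R)-3-[bis(3,4,5-trimethoxyphenyl)methyl]-5-oxooxolane-2-carboxylic acid)
Conditions: TEMPO (20 mol%), PhI(OAc)₂ (2.5 equiv), MeCN/H₂O 1:1, rt, 4 h
Reagents that add atoms: water, O (source of the new carboxyl oxygen)
Why: TEMPO/BAIB oxidation takes the primary alcohol through the aldehyde hydrate to the carboxylic acid, leaving the lactone and aryl ethers untouched; no stereocentre is altered.

**Step 4**
Reactants: 6
Product: 7 ((R)-4-[bis(3,4,5-trimethoxyphenyl)methyl]oxolan-2-one)
Conditions: [Ir(dF(CF₃)ppy)₂(dtbbpy)]PF₆ (1 mol%), Cs₂CO₃ (0.3 equiv), TIPS-SH (20 mol%), MeCN, blue LEDs, rt, 12 h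
Reagents that add atoms: none
Why: Photoredox hydrodecarboxylation oxidizes the α-alkoxy carboxylate, the radical loses CO₂, and thiol HAT delivers H to give the C5H₂ lactone. The C5 stereocentre is erased and the C4 centre is untouched.

**Step 5**
Reactants: 7 + 8 (iodomethane, MeI)
Product: 9 (peperomin C, (3S,4S)-4-[bis(3,4,5-trimethoxyphenyl)methyl]-3-methyloxolan-2-one)
Conditions: LiHMDS (1.1 equiv), THF, −78 °C, 45 min; then MeI (2 equiv), −78 → −30 °C, 2 h
Reagents that add atoms: MeI, CI
Why: The lactone enolate is C-alkylated by MeI anti to the bulky C4 diarylmethyl group (1,2-asymmetric induction), which sets C3 trans to C4.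

**Compound list**
1 | 3,4,5-trimethoxybenzyl chloride | COc1cc(CCl)cc(OC)c1OC | starting material
2 | 3,4,5-trimethoxyphenylboronic acid | COc1cc(B(O)O)cc(OC)c1OC | starting material
3 | bis(3,4,5-trimethoxyphenyl)methane | COc1cc(Cc2cc(OC)c(OC)c(OC)c2)cc(OC)c1OC | intermediate
4 | (S)-5-(hydroxymethyl)furan-2(5H)-one | O=C1C=C[C@@H](CO)O1 | starting material
5 | (4R,5S)-4-[bis(3,4,5-trimethoxyphenyl)methyl]-5-(hydroxymethyl)oxolan-2-one | O=C1C[C@H](C(c2cc(OC)c(OC)c(OC)c2)c2cc(OC)c(OC)c(OC)c2)[C@@H](CO)O1 | intermediate
6 | (2S,3R)-3-[bis(3,4,5-trimethoxyphenyl)methyl]-5-oxooxolane-2-carboxylic acid | O=C1C[C@H](C(c2cc(OC)c(OC)c(OC)c2)c2cc(OC)c(OC)c(OC)c2)[C@@H](C(=O)O)O1 | intermediate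
7 | (R)-4-[bis(3,4,5-trimethoxyphenyl)methyl]oxolan-2-one | O=C1C[C@H](C(c2cc(OC)c(OC)c(OC)c2)c2cc(OC)c(OC)c(OC)c2)CO1 | intermediate
8 | iodomethane | CI | starting material
9 | peperomin C | COc1cc(C(c2cc(OC)c(OC)c(OC)c2)[C@@H]2COC(=O)[C@H]2C)cc(OC)c1OC | target

**Total steps:** 5.
**Longest linear sequence:** 5 (1 → 3 → 5 → 6 → 7 → 9). The Suzuki step that makes 3 feeds into step 2 and lies on this longest path. From the purchased butenolide 4 alone the path is 4 steps.

**Three steps most likely to fail**
1. **Step 2 (proposed new step).** The hindered, stabilized diarylmethyl radical may add slowly or reversibly, and HAT at the butenolide γ-H could racemize the stereodirecting centre.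
   - Fallback: polar conjugate addition. Protect 4 as its TBS ether, add Ar₂CHLi (from 3, n-BuLi/TMEDA) with CuI·SMe₂ at −78 °C to give the trans-4,5 adduct, then remove the TBS group with TBAF to give 5.
2. **Step 3.** The TEMPO⁺ oxoammonium species could abstract hydride from the electron-rich Ar₂CH–H or oxidize an arene.
   - Fallback: change the C5-removal route. Oxidize 5 to the aldehyde with Dess–Martin periodinane, then decarbonylate with stoichiometric Wilkinson's complex (RhCl(PPh₃)₃, PhCN, reflux) to give 7 without passing through the acid.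
3. **Step 4.** The electron-rich arenes could divert the photoredox cycle, or the C5 radical could ring-open.
   - Fallback: Barton decarboxylation. Convert 6 to its N-hydroxypyridine-2-thione ester and irradiate with visible light in the presence of t-BuSH.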